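**Assumption:** the target SMILES has no stereocentre and no axis descriptor. The hindered C6–C8′ biaryl axis is therefore formed as the racemic atropisomer pair, and no enantiocontrol is attempted.

## Retrosynthesis
1. The C6–C8′ biaryl bond is formed last, by Ag(I)-mediated phenoxyl-radical cross-coupling of 2-ethoxy-7-methyljuglone (coupling through its ortho carbon C6) with 3-ethoxy-7-methyljuglone (coupling through its para carbon C8′).
2. Each juglone monomer is made by a Diels–Alder reaction of 2-ethoxy-1,4-benzoquinone with 1,1-bis(trimethylsilyloxy)-3-methylbutadiene. Base-induced loss of TMSO⁻ and DDQ dehydrogenation then give the phenol.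
3. The two ethoxy regiochemistries come from the same two partners: thermal conditions give the 3-ethoxy monomer and BF₃ gives the 2-ethoxy monomer.
4. 2-Ethoxybenzoquinone comes from benzoquinone and ethanol, and the diene comes from 3-methylbut-2-enoic acid.
5. Ring order: the ethoxyquinone ring exists first, the phenolic ring is built onto it in each monomer, and the biaryl bond is formed last.

## Route

**Step 1**
Reactants: **1** 3-methylbut-2-enoic acid
Product: **2** 1,1-bis(trimethylsilyloxy)-3-methylbuta-1,3-diene
Conditions: LDA (2.1 equiv), THF, –78 °C; then TMSCl (2.2 equiv), –78 °C → rt; concentrate, use crude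
Reagents that add atoms: TMSCl, C[Si](C)(C)Cl
Why: γ-Deprotonation of the carboxylate gives the ene-diolate dianion, and O,O-silylation gives the bis-silyl ketene acetal diene (silyl ketene acetal formation). Its C1 carries both oxygens, so the future peri-oxygen is already in place.

**Step 2**
Reactants: **3** 1,4-benzoquinone (2 equiv)
Product: **4** 2-ethoxy-1,4-benzoquinone
Conditions: EtOH (1 equiv), cat. H₂SO₄, MeCN, rt; then Ag₂O, rt (one pot)
Reagents that add atoms: ethanol, CCO
Why: Acid-catalysed oxa-Michael addition of EtOH to the quinone gives 2-ethoxyhydroquinone, which excess quinone or Ag₂O reoxidises to the quinone (conjugate addition/reoxidation). Limiting the EtOH to 1 equiv suppresses bis-addition.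

**Step 3**
Reactants: **2** diene (1.5 equiv), **4** 2-ethoxy-1,4-benzoquinone
Product: **5** cis-fused cycloadduct with thermal regiochemistry (racemic; one enantiomer drawn)
Conditions: PhMe, 60 °C, 12 h; concentrate, use crude (same flask continues into Step 4)
Reagents that add atoms: none
Why: Proposed new method: a thermal Diels–Alder reaction of a 1,1-dioxygenated diene with the unsubstituted C5=C6 bond of a 2-alkoxyquinone, in the spirit of Brassard/Danishefsky quinone annulations; the closest known reaction type is the Diels–Alder reaction of 1-oxygenated dienes with 2-methoxyquinones. The C4=O of **4** is a vinylogous ester, so C1=O is the stronger acceptor and C5 is the electrophilic terminus. The nucleophilic CH₂ terminus of **2** bonds to C5 and the C(OTMS)₂ terminus bonds to C6. The peri-oxygen carbon therefore sits next to the carbonyl that is adjacent to C–OEt, which places the ethoxy at C3 of the final naphthoquinone. Suprafacial addition gives the cis ring fusion; these two sp³ centres are destroyed in Step 4.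

**Step 4**
Reactants: **5** cycloadduct
Product: **6** 3-ethoxy-5-hydroxy-7-methyl-1,4-naphthoquinone
Conditions: DBU (1.5 equiv), PhMe, rt; then DDQ (1.1 equiv), rt; aq. NH₄Cl work-up
Reagents that add atoms: none
Why: DBU enolises the ring-fusion C–H that is α to the quinone carbonyl, and E1cB loss of TMSO⁻ from the neighbouring ketal carbon gives a silyl enol ether (E1cB elimination). DDQ then dehydrogenates the dihydro ring to the aromatic ring (dihydronaphthalene → naphthalene oxidation), and the aryl silyl ether is cleaved on work-up to the peri-hydroxy quinone. All ring-fusion stereochemistry is lost.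

**Step 5**
Reactants: **2** diene (1.3 equiv), **4** 2-ethoxy-1,4-benzoquinone
Product: **7** cis-fused cycloadduct with BF₃ regiochemistry (racemic; one enantiomer drawn)
Conditions: **4** + BF₃·OEt₂ (1.1 equiv), CH₂Cl₂, –78 °C; add **2**; –78 → –20 °C; quench with Et₃N (3 equiv) at –20 °C; filter through Celite, concentrate, use crude (same flask continues into Step 6)
Reagents that add atoms: none
Why: Proposed new method: monodentate BF₃ binds the more basic vinylogous-ester C4=O of **4**, which makes C6 the electrophilic terminus and reverses the regiochemistry of Step 3; the closest known reaction type is the Lewis-acid regio-reversal of 2-alkoxyquinone Diels–Alder reactions. The CH₂ terminus of the diene bonds to C6 and the C(OTMS)₂ terminus bonds to C5, so the peri-oxygen carbon sits next to the carbonyl attached to the C–H carbon of the quinone ring (ethoxy at C2 of the final naphthoquinone). The cis ring fusion again comes from suprafacial addition. The Et₃N quench neutralises BF₃ before the acid-labile bis-silyl ketal is handled.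

**Step 6**
Reactants: **7** cycloadduct
Product: **8** 2-ethoxy-5-hydroxy-7-methyl-1,4-naphthoquinone
Conditions: DBU (1.5 equiv), PhMe, rt; then DDQ (1.1 equiv), rt; aq. NH₄Cl work-up
Reagents that add atoms: none
Why: As in Step 4, E1cB loss of TMSO⁻ after enolisation of the ring-fusion C–H, then DDQ aromatisation and silyl cleavage give the phenol; the ring-fusion stereocentres are destroyed.

**Step 7 (key radical step)**
Reactants: **8** 2-ethoxy-7-methyljuglone (2 equiv), **6** 3-ethoxy-7-methyljuglone
Product: **9** 3,2′-diethoxyisodiospyrin
Conditions: Ag₂O (3 equiv), CH₂Cl₂ (0.02 M), 25 °C, dark, 12 h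
Reagents that add atoms: none
Why: Proposed new method: Ag(I) oxidises the peri-hydroxy-quinone phenols to phenoxyl radicals. Their spin density sits on O, on the ortho carbon (C6 of **8**) and on the para carbon (C8′ of **6**). C–C radical cross-coupling followed by tautomerisation restores the phenol and forms the 6,8′ bond (oxidative phenol radical coupling, the closest known reaction being the biomimetic dimerisation of 7-methyljuglone). Excess **8** suppresses homodimerisation of **6**, and the 6,6′ and 8,8′ isomers are removed by chromatography. There are no sp³ stereocentres, and the axis is formed racemic.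

## Compound list
1 | 3-methylbut-2-enoic acid | CC(C)=CC(=O)O | starting material
2 | 1,1-bis(trimethylsilyloxy)-3-methylbuta-1,3-diene | C=C(C)C=C(O[Si](C)(C)C)O[Si](C)(C)C | intermediate
3 | 1,4-benzoquinone | O=C1C=CC(=O)C=C1 | starting material
4 | 2-ethoxy-1,4-benzoquinone | CCOC1=CC(=O)C=CC1=O | intermediate
5 | cis-fused cycloadduct, thermal regiochemistry (racemic, one enantiomer shown) | CCOC1=CC(=O)[C@H]2CC(C)=CC(O[Si](C)(C)C)(O[Si](C)(C)C)[C@H]2C1=O | intermediate
6 | 3-ethoxy-5-hydroxy-7-methyl-1,4-naphthoquinone | CCOC1=CC(=O)c2cc(C)cc(O)c2C1=O | intermediate
7 | cis-fused cycloadduct, BF₃ regiochemistry (racemic, one enantiomer shown) | CCOC1=CC(=O)[C@H]2C(O[Si](C)(C)C)(O[Si](C)(C)C)C=C(C)C[C@H]2C1=O | intermediate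
8 | 2-ethoxy-5-hydroxy-7-methyl-1,4-naphthoquinone | CCOC1=CC(=O)c2c(O)cc(C)cc2C1=O | intermediate
9 | 3,2′-diethoxyisodiospyrin | CCOC1=CC(=O)c2c(cc(C)c(-c3c(C)cc(O)c4c3C(=O)C=C(OCC)C4=O)c2O)C1=O | target

## Totals
- Total steps: 7. Steps 3 + 4 and Steps 5 + 6 are each run in one flask without isolating the cycloadduct.
- Longest linear sequence: 4 steps (1 → 2 → 5 → 6 → 9, or 3 → 4 → 5 → 6 → 9, or 3 → 4 → 7 → 8 → 9).

## Three steps most likely to fail
1. **Step 7** (cross-coupling selectivity: C6 versus C8 coupling, and hetero- versus homo-coupling).
   - Fallback: a non-radical Suzuki–Miyaura coupling of the C6-iodo derivative of **8** (ortho-directed iodination) with the C8′-pinacolboronate of **6** (Ir-catalysed C–H borylation).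
2. **Step 5** (the BF₃ regio-reversal, with a very acid-sensitive silyl ketene acetal diene).
   - Fallback: make 7-methyljuglone by the Step 3/4 sequence with unsubstituted benzoquinone, then install the 2-ethoxy group by Ce(III)-catalysed oxa-Michael addition of EtOH with air reoxidation, separating regioisomers.
3. **Step 3** (the new Diels–Alder reaction with the bis-silyl ketene acetal diene, which could instead undergo Mukaiyama–Michael addition or electron transfer with the quinone).
   - Fallback: use the 1-methoxy-1-silyloxy diene made from methyl 3-methylbut-2-enoate, which gives the 5-OMe monomer, then peri-selective BCl₃ demethylation to **6**.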